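**Plan**
- Retrosynthesis: the esters, the C3 alcohol, the C4 hydroxymethyl group and the C8 methylene are cut back to bicyclic enedione 16. Ring A is then cut at C4–C5 (aldol) and C1–C10 (Michael), and the side-chain bond C9–C11 (conjugate addition) falls in the same operation.
- Forward: ring B is never closed; it is the carbocycle of 4-methoxy-2-methylphenol, dearomatised to enone 7. Side-chain iodide 4, enone 7 and silyl enone 11 are joined in one pot, in which ring A is the only and last ring closed.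
- Enabling feature: in ring B, C5, C10 and C9 are the carbonyl, α- and β-carbons of a 2-methylcyclohexenone and C8 is a masked ketone. The C9 side chain, the quaternary C10 and the four carbons C1–C4 of ring A can therefore all be hung on this triad.
- Stereochemistry: C9 comes from a chiral Cu–NHC catalyst and C10 from alkylation anti to the C9 side chain. C5 and C4 come from Li/NH3 reductive hydroxymethylation, C3 from equatorial-selective hydride reduction, and both E alkenes are bought.

Key step: step 7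

Remarks: C-numbers are those of the labdane skeleton (ring A = C1–C5 and C10, ring B = C5–C10); R = (3E)-3-methyl-5-[(triisopropylsilyl)oxy]pent-3-en-1-yl; the enantiomer of the chiral NHC precursor in step 7 is assumed to be the one that gives the 3S adduct, its sense of induction being settled in a trial run.

Step 1
Reactants: 1 (2E)-3-methylpent-2-en-4-yn-1-ol
Product: 2 triisopropyl{[(2E)-3-methylpent-2-en-4-yn-1-yl]oxy}silane
Conditions: TIPSCl, imidazole, DMF, rt
Reagents that add atoms: triisopropylsilyl chloride, CC(C)[Si](Cl)(C(C)C)C(C)C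
Why: Silylation of a primary allylic alcohol is routine and should give an ether that tolerates the organometallic, basic, acidic and dissolving-metal steps ahead, the E geometry being bought.

Step 2
Reactants: 2 triisopropyl{[(2E)-3-methylpent-2-en-4-yn-1-yl]oxy}silane
Product: 3 triisopropyl{[(2E)-3-methylpenta-2,4-dien-1-yl]oxy}silane
Conditions: H2 (1 atm), Pd/CaCO3 poisoned with Pb(OAc)2, quinoline, hexane, rt
Reagents that add atoms: none
Why: Lindlar-type semi-hydrogenation should reduce the terminal alkyne to the vinyl group and stop there, leaving the trisubstituted E alkene untouched.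

Step 3
Reactants: 3 triisopropyl{[(2E)-3-methylpenta-2,4-dien-1-yl]oxy}silane
Product: 4 {[(2E)-5-iodo-3-methylpent-2-en-1-yl]oxy}triisopropylsilane
Conditions: Cp2Zr(H)Cl, THF, rt; then I2, 0 °C
Reagents that add atoms: iodine, II
Why: Hydrozirconation should add Zr–H across the less hindered terminal double bond of the diene in a 1,2-sense to give the primary homoallylic alkylzirconium, and iodinolysis should then give the primary iodide without touching the trisubstituted alkene.

Step 4
Reactants: 5 4-methoxy-2-methylphenol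
Product: 6 4,4-dimethoxy-2-methylcyclohexa-2,5-dien-1-one
Conditions: PhI(OAc)2, MeOH, 0 °C to rt
Reagents that add atoms: methanol, CO
Why: Oxidative dearomatisation of a para-methoxyphenol in methanol should give the quinone monoketal, which turns the arene into ring B with C5 as carbonyl and C8 as masked ketone.

Step 5
Reactants: 6 4,4-dimethoxy-2-methylcyclohexa-2,5-dien-1-one
Product: 7 4,4-dimethoxy-2-methylcyclohex-2-en-1-one
Conditions: H2 (1 atm), RhCl(PPh3)3 (5 mol %), benzene, rt
Reagents that add atoms: none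
Why: RhCl(PPh3)3 should hydrogenate the unhindered disubstituted double bond much faster than the methyl-bearing trisubstituted one (chemoselective homogeneous hydrogenation), leaving the 2-methyl enone needed for the key step.

Step 6
Reactants: 8 (1-bromoethenyl)trimethylsilane; 9 N-methoxy-N-methylpropanamide
Product: 11 2-(trimethylsilyl)pent-1-en-3-one, via vinyl Grignard reagent 10 (not isolated)
Conditions: Mg, THF, reflux; then 9, THF, 0 °C; inverse quench into cold 1 M HCl
Reagents that add atoms: none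
Why: The α-silylvinyl Grignard reagent should acylate the Weinreb amide through a stable chelate that releases the ketone only on the acid quench (Weinreb ketone synthesis), which also protonates the liberated amine so that it cannot add to the new enone.

Step 7
Reactants: 4 {[(2E)-5-iodo-3-methylpent-2-en-1-yl]oxy}triisopropylsilane; 7 4,4-dimethoxy-2-methylcyclohex-2-en-1-one; 11 2-(trimethylsilyl)pent-1-en-3-one
Product: 16 (4aS,5S)-1,4a-dimethyl-5-R-4,4a,7,8-tetrahydronaphthalene-2,6(3H,5H)-dione, via Grignard reagent 12 (not isolated), via magnesium enolate 13 (not isolated), via silyl diketone 14 (not isolated), via ketal enone 15 (not isolated)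
Conditions: Mg, Et2O, rt (4 to 12); Cu(OTf)2 (5 mol %), chiral hydroxyalkyl N-mesityl imidazolinium hexafluorophosphate (NHC precursor, 6 mol %), 7, Et2O, −30 °C; then 11, THF, −78 to 0 °C; then NaOMe, MeOH, 50 °C; then 1 M HCl, THF, 0 °C
Reagents that add atoms: water, O
Why: Grignard reagent 12 should transmetalate to an NHC-bound organocopper that adds to the β-carbon C9 of enone 7 through a copper π-complex and reductive elimination from trivalent copper, giving the regiodefined magnesium enolate 13; this adds through C10 to the CH2 terminus of silyl enone 11, methoxide then removes the silyl group and closes ring A by aldol addition of C4 to the ring B carbonyl C5 with E1cB dehydration, and the acid wash unmasks the C8 ketone. The closest known reaction types are the copper–NHC-catalysed asymmetric conjugate addition of Grignard reagents to 2-methylcycloalkenones with enolate trapping and the Stork–Boeckman conjugate addition–annulation with α-silyl vinyl ketones, a regiospecific Robinson annulation. Ring A is closed in a 6-(enolendo)-exo-trig aldol mode and is locked in by irreversible dehydration to the enone. C9 is set by the chiral ligand, and C10 is set by C9 because the electrophile enters anti to the pseudoaxial side chain, which places the C10 methyl cis to that chain. The step needs enolate regiocontrol, secured by generating the enolate directionally from the enone and trapping it before proton transfer, with the silyl group suppressing acceptor polymerisation and stabilising the adduct enolate. It also needs site-selective ring closure, secured because only the C4-to-C5 aldol gives a six-membered enone while the bridged ketol from C6 reverts under the equilibrating base.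

Step 8
Reactants: 16 (4aS,5S)-1,4a-dimethyl-5-R-4,4a,7,8-tetrahydronaphthalene-2,6(3H,5H)-dione
Product: 17 (4aS,5R)-1,4a-dimethyl-6-methylidene-5-R-4,4a,5,6,7,8-hexahydronaphthalen-2(3H)-one
Conditions: Ph3PCH3Br, KOtBu, THF, 0 °C
Reagents that add atoms: methyltriphenylphosphonium bromide, C[P+](c1ccccc1)(c1ccccc1)c1ccccc1.[Br-]
Why: Wittig methylenation should take the saturated C8 ketone in preference to the tetrasubstituted enone carbonyl at C3, as with the saturated carbonyl of the Wieland–Miescher ketone, while C9 keeps its thermodynamically preferred equatorial side chain.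

Step 9
Reactants: 17 (4aS,5R)-1,4a-dimethyl-6-methylidene-5-R-4,4a,5,6,7,8-hexahydronaphthalen-2(3H)-one
Product: 19 (1S,4aS,5R,8aS)-1-(hydroxymethyl)-1,4a-dimethyl-6-methylidene-5-R-octahydronaphthalen-2(1H)-one, via lithium enolate 18 (not isolated)
Conditions: Li (2.1 equiv), NH3(l)/THF, t-BuOH (1.0 equiv), −78 °C; evaporate NH3; CH2O (g, from cracked paraformaldehyde), THF, −78 °C; aq NH4Cl
Reagents that add atoms: formaldehyde, C=O
Why: Dissolving-metal reduction of the enone should give the trans ring fusion by axial protonation at C5 anti to the C10 methyl, and the regiodefined C3–C4 lithium enolate should be hydroxymethylated on the face away from the axial C10 methyl, putting CH2OH equatorial and CH3 axial at C4 (Stork reductive alkylation, aldol with formaldehyde).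

Step 10
Reactants: 19 (1S,4aS,5R,8aS)-1-(hydroxymethyl)-1,4a-dimethyl-6-methylidene-5-R-octahydronaphthalen-2(1H)-one
Product: 20 (1S,2R,4aS,5R,8aS)-1-(hydroxymethyl)-1,4a-dimethyl-6-methylidene-5-R-decahydronaphthalen-2-ol
Conditions: NaBH4, MeOH, 0 °C
Reagents that add atoms: none
Why: NaBH4 should deliver hydride along the axial trajectory of the 4,4-disubstituted 3-ketone to give the equatorial C3 alcohol, and prompt reduction removes the retro-aldol-prone β-hydroxy ketone.

Step 11
Reactants: 20 (1S,2R,4aS,5R,8aS)-1-(hydroxymethyl)-1,4a-dimethyl-6-methylidene-5-R-decahydronaphthalen-2-ol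
Product: 21 [(1S,2R,4aS,5R,8aS)-2-hydroxy-1,4a-dimethyl-6-methylidene-5-R-decahydronaphthalen-1-yl]methyl (2E)-2-methylbut-2-enoate
Conditions: tigloyl chloride (1.1 equiv), pyridine, DMAP (cat.), CH2Cl2, −20 to 0 °C
Reagents that add atoms: tigloyl chloride [(2E)-2-methylbut-2-enoyl chloride], C/C=C(\C)C(=O)Cl
Why: The primary neopentyl alcohol should be acylated faster than the equatorial secondary alcohol flanked by the quaternary C4, as in the selective acylation of the primary hydroxyl of hederagenin-type 3,23-diols (chemoselective esterification).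

Step 12
Reactants: 21 [(1S,2R,4aS,5R,8aS)-2-hydroxy-1,4a-dimethyl-6-methylidene-5-R-decahydronaphthalen-1-yl]methyl (2E)-2-methylbut-2-enoate
Product: 22 [(1S,2R,4aS,5R,8aS)-2-acetoxy-1,4a-dimethyl-6-methylidene-5-R-decahydronaphthalen-1-yl]methyl (2E)-2-methylbut-2-enoate
Conditions: Ac2O, pyridine, DMAP (cat.), rt
Reagents that add atoms: acetic anhydride, CC(=O)OC(C)=O
Why: DMAP-catalysed acetylation of the only remaining free hydroxyl is standard and should fix the C3 acetate before any acyl migration from the neighbouring tiglate.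

Step 13
Reactants: 22 [(1S,2R,4aS,5R,8aS)-2-acetoxy-1,4a-dimethyl-6-methylidene-5-R-decahydronaphthalen-1-yl]methyl (2E)-2-methylbut-2-enoate
Product: 23 [(1S,2R,4aS,5R,8aS)-2-acetoxy-5-[(3E)-5-hydroxy-3-methylpent-3-en-1-yl]-1,4a-dimethyl-6-methylidenedecahydronaphthalen-1-yl]methyl (2E)-2-methylbut-2-enoate (target; labdane numbering 3R,4S,5S,9R,10S)
Conditions: HF·pyridine, THF/pyridine, 0 °C to rt
Reagents that add atoms: none
Why: Pyridine-buffered HF should cleave the primary TIPS ether and leave both esters, the exocyclic methylene and the allylic alcohol intact (fluoride desilylation).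

**Compound list**
1 | (2E)-3-methylpent-2-en-4-yn-1-ol | C#C/C(C)=C/CO | starting material
2 | triisopropyl{[(2E)-3-methylpent-2-en-4-yn-1-yl]oxy}silane | C#C/C(C)=C/CO[Si](C(C)C)(C(C)C)C(C)C | intermediate
3 | triisopropyl{[(2E)-3-methylpenta-2,4-dien-1-yl]oxy}silane | C=C/C(C)=C/CO[Si](C(C)C)(C(C)C)C(C)C | intermediate
4 | {[(2E)-5-iodo-3-methylpent-2-en-1-yl]oxy}triisopropylsilane | ICC/C(C)=C/CO[Si](C(C)C)(C(C)C)C(C)C | intermediate
5 | 4-methoxy-2-methylphenol | COc1ccc(O)c(C)c1 | starting material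
6 | 4,4-dimethoxy-2-methylcyclohexa-2,5-dien-1-one | COC1(OC)C=CC(=O)C(C)=C1 | intermediate
7 | 4,4-dimethoxy-2-methylcyclohex-2-en-1-one | COC1(OC)CCC(=O)C(C)=C1 | intermediate
8 | (1-bromoethenyl)trimethylsilane | C=C(Br)[Si](C)(C)C | starting material
9 | N-methoxy-N-methylpropanamide | CCC(=O)N(C)OC | starting material
10 | [1-(trimethylsilyl)ethenyl]magnesium bromide | C=C([Mg]Br)[Si](C)(C)C | intermediate
11 | 2-(trimethylsilyl)pent-1-en-3-one | CCC(=O)C(=C)[Si](C)(C)C | intermediate
12 | {(3E)-3-methyl-5-[(triisopropylsilyl)oxy]pent-3-en-1-yl}magnesium iodide | I[Mg]CC/C(C)=C/CO[Si](C(C)C)(C(C)C)C(C)C | intermediate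
13 | iodomagnesium (3S)-4,4-dimethoxy-2-methyl-3-[(3E)-3-methyl-5-[(triisopropylsilyl)oxy]pent-3-en-1-yl]cyclohex-1-en-1-olate | COC1(OC)CCC(O[Mg]I)=C(C)[C@@H]1CC/C(C)=C/CO[Si](C(C)C)(C(C)C)C(C)C | intermediate
14 | (2S,3S)-4,4-dimethoxy-2-methyl-3-[(3E)-3-methyl-5-[(triisopropylsilyl)oxy]pent-3-en-1-yl]-2-[3-oxo-2-(trimethylsilyl)pentyl]cyclohexan-1-one (silyl-bearing carbon unassigned) | COC1(OC)CCC(=O)[C@@](C)(CC([Si](C)(C)C)C(=O)CC)[C@@H]1CC/C(C)=C/CO[Si](C(C)C)(C(C)C)C(C)C | intermediate
15 | (4aS,5S)-6,6-dimethoxy-1,4a-dimethyl-5-[(3E)-3-methyl-5-[(triisopropylsilyl)oxy]pent-3-en-1-yl]-4,4a,5,6,7,8-hexahydronaphthalen-2(3H)-one | COC1(OC)CCC2=C(C)C(=O)CC[C@@]2(C)[C@@H]1CC/C(C)=C/CO[Si](C(C)C)(C(C)C)C(C)C | intermediate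
16 | (4aS,5S)-1,4a-dimethyl-5-[(3E)-3-methyl-5-[(triisopropylsilyl)oxy]pent-3-en-1-yl]-4,4a,7,8-tetrahydronaphthalene-2,6(3H,5H)-dione | O=C1CCC2=C(C)C(=O)CC[C@@]2(C)[C@@H]1CC/C(C)=C/CO[Si](C(C)C)(C(C)C)C(C)C | intermediate
17 | (4aS,5R)-1,4a-dimethyl-6-methylidene-5-[(3E)-3-methyl-5-[(triisopropylsilyl)oxy]pent-3-en-1-yl]-4,4a,5,6,7,8-hexahydronaphthalen-2(3H)-one | C=C1CCC2=C(C)C(=O)CC[C@@]2(C)[C@@H]1CC/C(C)=C/CO[Si](C(C)C)(C(C)C)C(C)C | intermediate
18 | lithium (4aS,5R,8aS)-1,4a-dimethyl-6-methylidene-5-[(3E)-3-methyl-5-[(triisopropylsilyl)oxy]pent-3-en-1-yl]-3,4,4a,5,6,7,8,8a-octahydronaphthalen-2-olate | C=C1CC[C@H]2[C@@](C)(CCC(O[Li])=C2C)[C@@H]1CC/C(C)=C/CO[Si](C(C)C)(C(C)C)C(C)C | intermediate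
19 | (1S,4aS,5R,8aS)-1-(hydroxymethyl)-1,4a-dimethyl-6-methylidene-5-[(3E)-3-methyl-5-[(triisopropylsilyl)oxy]pent-3-en-1-yl]octahydronaphthalen-2(1H)-one | C=C1CC[C@H]2[C@@](C)(CCC(=O)[C@]2(C)CO)[C@@H]1CC/C(C)=C/CO[Si](C(C)C)(C(C)C)C(C)C | intermediate
20 | (1S,2R,4aS,5R,8aS)-1-(hydroxymethyl)-1,4a-dimethyl-6-methylidene-5-[(3E)-3-methyl-5-[(triisopropylsilyl)oxy]pent-3-en-1-yl]decahydronaphthalen-2-ol | C=C1CC[C@H]2[C@@](C)(CC[C@@H](O)[C@]2(C)CO)[C@@H]1CC/C(C)=C/CO[Si](C(C)C)(C(C)C)C(C)C | intermediate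
21 | [(1S,2R,4aS,5R,8aS)-2-hydroxy-1,4a-dimethyl-6-methylidene-5-[(3E)-3-methyl-5-[(triisopropylsilyl)oxy]pent-3-en-1-yl]decahydronaphthalen-1-yl]methyl (2E)-2-methylbut-2-enoate | C=C1CC[C@H]2[C@@](C)(CC[C@@H](O)[C@]2(C)COC(=O)/C(C)=C/C)[C@@H]1CC/C(C)=C/CO[Si](C(C)C)(C(C)C)C(C)C | intermediate
22 | [(1S,2R,4aS,5R,8aS)-2-acetoxy-1,4a-dimethyl-6-methylidene-5-[(3E)-3-methyl-5-[(triisopropylsilyl)oxy]pent-3-en-1-yl]decahydronaphthalen-1-yl]methyl (2E)-2-methylbut-2-enoate | C=C1CC[C@H]2[C@@](C)(CC[C@@H](OC(C)=O)[C@]2(C)COC(=O)/C(C)=C/C)[C@@H]1CC/C(C)=C/CO[Si](C(C)C)(C(C)C)C(C)C | intermediate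
23 | [(1S,2R,4aS,5R,8aS)-2-acetoxy-5-[(3E)-5-hydroxy-3-methylpent-3-en-1-yl]-1,4a-dimethyl-6-methylidenedecahydronaphthalen-1-yl]methyl (2E)-2-methylbut-2-enoate | C=C1CC[C@H]2[C@@](C)(CC[C@@H](OC(C)=O)[C@]2(C)COC(=O)/C(C)=C/C)[C@@H]1CC/C(C)=C/CO | target

**Totals**
Total step count: 13. Longest linear sequence: 10 steps (steps 1, 2, 3, 7, 8, 9, 10, 11, 12, 13).

**Steps most likely to fail**

Step 7. The conjugate addition may be slow at a β-carbon flanked by the ketal and the α-methyl group, with erosion of enantioselectivity, and the hindered magnesium enolate may undergo proton transfer or trigger polymerisation of the acceptor instead of adding to it. The fallback sets out from 4 and 7 (with 11) and returns at 16. The copper-catalysed addition of 12 to 7 is run on its own in the presence of TMSCl, and the product is isolated as the silyl enol ether trimethyl{[(3S)-4,4-dimethoxy-2-methyl-3-R-cyclohex-1-en-1-yl]oxy}silane F1. MeLi in THF regenerates the regiodefined enolate as lithium (3S)-4,4-dimethoxy-2-methyl-3-R-cyclohex-1-en-1-olate F2, which is added to 11 at −78 °C. Diketone 14 is then isolated, cyclised to 15 with KOH in methanol, and 15 is hydrolysed to 16 with 1 M HCl.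

Step 9. The enolate may be protonated instead of forming the C–C bond, formaldehyde may add more than once, and excess lithium may cleave the allylic silyl ether reductively. The fallback sets out from 17 and returns at 19. The Li/NH3 reduction is run as before, but enolate 18 is silylated (TMSCl, Et3N) and isolated as trimethyl{[(4aS,5R,8aS)-1,4a-dimethyl-6-methylidene-5-R-3,4,4a,5,6,7,8,8a-octahydronaphthalen-2-yl]oxy}silane F3. A Yb(OTf)3-catalysed Mukaiyama aldol reaction of F3 with aqueous formaldehyde in THF then gives 19 under non-basic conditions.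

Step 8. The ylide may discriminate poorly between the two carbonyl groups or merely enolise the enedione. The fallback sets out from 15, isolated by leaving out the acid wash of step 7, and returns at 20. Li/NH3/t-BuOH gives lithium (4aR,5S,8aS)-6,6-dimethoxy-1,4a-dimethyl-5-R-3,4,4a,5,6,7,8,8a-octahydronaphthalen-2-olate F4. Formaldehyde converts it to (1S,4aR,5S,8aS)-1-(hydroxymethyl)-6,6-dimethoxy-1,4a-dimethyl-5-R-octahydronaphthalen-2(1H)-one F5. NaBH4 gives (1S,2R,4aR,5S,8aS)-1-(hydroxymethyl)-6,6-dimethoxy-1,4a-dimethyl-5-R-decahydronaphthalen-2-ol F6. PPTS in wet acetone frees (1S,4aS,5S,6R,8aR)-6-hydroxy-5-(hydroxymethyl)-5,8a-dimethyl-1-R-octahydronaphthalen-2(1H)-one F7, in which the C8 carbonyl is the only ketone. Excess Ph3P=CH2 (from Ph3PCH3Br and KOtBu) then gives 20.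

**Further compounds**
F1 | step 7 | trimethyl{[(3S)-4,4-dimethoxy-2-methyl-3-[(3E)-3-methyl-5-[(triisopropylsilyl)oxy]pent-3-en-1-yl]cyclohex-1-en-1-yl]oxy}silane | COC1(OC)CCC(O[Si](C)(C)C)=C(C)[C@@H]1CC/C(C)=C/CO[Si](C(C)C)(C(C)C)C(C)C
F2 | step 7 | lithium (3S)-4,4-dimethoxy-2-methyl-3-[(3E)-3-methyl-5-[(triisopropylsilyl)oxy]pent-3-en-1-yl]cyclohex-1-en-1-olate | COC1(OC)CCC(O[Li])=C(C)[C@@H]1CC/C(C)=C/CO[Si](C(C)C)(C(C)C)C(C)C
F3 | step 9 | trimethyl{[(4aS,5R,8aS)-1,4a-dimethyl-6-methylidene-5-[(3E)-3-methyl-5-[(triisopropylsilyl)oxy]pent-3-en-1-yl]-3,4,4a,5,6,7,8,8a-octahydronaphthalen-2-yl]oxy}silane | C=C1CC[C@H]2[C@@](C)(CCC(O[Si](C)(C)C)=C2C)[C@@H]1CC/C(C)=C/CO[Si](C(C)C)(C(C)C)C(C)C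
F4 | step 8 | lithium (4aR,5S,8aS)-6,6-dimethoxy-1,4a-dimethyl-5-[(3E)-3-methyl-5-[(triisopropylsilyl)oxy]pent-3-en-1-yl]-3,4,4a,5,6,7,8,8a-octahydronaphthalen-2-olate | COC1(OC)CC[C@H]2[C@@](C)(CCC(O[Li])=C2C)[C@@H]1CC/C(C)=C/CO[Si](C(C)C)(C(C)C)C(C)C
F5 | step 8 | (1S,4aR,5S,8aS)-1-(hydroxymethyl)-6,6-dimethoxy-1,4a-dimethyl-5-[(3E)-3-methyl-5-[(triisopropylsilyl)oxy]pent-3-en-1-yl]octahydronaphthalen-2(1H)-one | COC1(OC)CC[C@H]2[C@@](C)(CCC(=O)[C@]2(C)CO)[C@@H]1CC/C(C)=C/CO[Si](C(C)C)(C(C)C)C(C)C
F6 | step 8 | (1S,2R,4aR,5S,8aS)-1-(hydroxymethyl)-6,6-dimethoxy-1,4a-dimethyl-5-[(3E)-3-methyl-5-[(triisopropylsilyl)oxy]pent-3-en-1-yl]decahydronaphthalen-2-ol | COC1(OC)CC[C@H]2[C@@](C)(CC[C@@H](O)[C@]2(C)CO)[C@@H]1CC/C(C)=C/CO[Si](C(C)C)(C(C)C)C(C)C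
F7 | step 8 | (1S,4aS,5S,6R,8aR)-6-hydroxy-5-(hydroxymethyl)-5,8a-dimethyl-1-[(3E)-3-methyl-5-[(triisopropylsilyl)oxy]pent-3-en-1-yl]octahydronaphthalen-2(1H)-one | O=C1CC[C@H]2[C@@](C)(CC[C@@H](O)[C@]2(C)CO)[C@@H]1CC/C(C)=C/CO[Si](C(C)C)(C(C)C)C(C)C
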